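The plan rests on opening ring B (C5–C10) at a C7=C8 double bond. The isopropyl carbons C11–C13 hang on C7, the direct neighbour of C8. Ring and side chain therefore trace back to one enyne: C7≡C11–C12 as a methyl-capped alkyne and C8=C13 as an allyl terminus. A single ring-closing enyne metathesis then forges C7=C8, ring B and the C11=C13 methylene at once. The precursor is a fully substituted ring A cyclohexanone from (R)-linalool. It carries the allyl group on C10 and a butynyl carbinol arm on C5, with C4, C5, C6 and C10 already set. O6 is esterified there as a phosphonoacetate, so the crowded axial 6β-oxygen is never acylated on the decalin.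

Key step: step 12

Remark: eudesmane numbering is used for all intermediates (C14 and C15 are the methyl groups on C10 and C4). Commercial (R)-(−)-linalool is assumed to be enantiomerically pure enough to be the only source of absolute configuration at C4, from which C5 and C10 are relayed.

Step 1
Reactants: 1 (R)-(−)-linalool
Product: 3 (4R)-4-hydroxy-4-methylhex-5-enal (in equilibrium with its five-membered lactol), via secondary ozonide 2 (not isolated)
Conditions: O3 (about 1 equiv, Sudan Red 7B end point), CH2Cl2, −78 °C; then Me2S, −78 °C to rt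
Reagents that add atoms: ozone, O=[O+][O-]
Why: Chemoselective ozonolysis with reductive work-up, in which the electron-rich trisubstituted prenyl double bond consumes ozone much faster than the monosubstituted vinyl group, while the carbinol stereocentre (future C4) is not involved.

Step 2
Reactants: 3 (4R)-4-hydroxy-4-methylhex-5-enal; 4 isopropenylmagnesium bromide
Product: 5 (6R)-2,6-dimethylocta-1,7-diene-3,6-diol (both C3 epimers)
Conditions: 4 (3 equiv), THF, 0 °C to rt
Reagents that add atoms: none
Why: Grignard addition to the aldehyde released from the lactol once the first equivalent has deprotonated the hydroxyl group; the new carbinol carbon (future C1) forms without control, which is harmless because step 4 turns it into a ketone.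

Step 3
Reactants: 5 (6R)-2,6-dimethylocta-1,7-diene-3,6-diol
Product: 6 (4R)-2,4-dimethylcyclohex-2-ene-1,4-diol (both C1 epimers)
Conditions: second-generation Grubbs catalyst RuCl2(=CHPh)(PCy3)(H2IMes) (2 mol %), CH2Cl2 (0.02 M), reflux
Reagents that add atoms: none
Why: Ring-closing olefin metathesis of a 1,7-diene, with initiation at the vinyl group and closure onto the 1,1-disubstituted alkene, should give six-membered ring A with its trisubstituted C5=C10 bond, driven by loss of ethylene.

Step 4
Reactants: 6 (4R)-2,4-dimethylcyclohex-2-ene-1,4-diol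
Product: 7 (4R)-4-hydroxy-2,4-dimethylcyclohex-2-en-1-one
Conditions: activated MnO2 (excess), CH2Cl2, rt
Reagents that add atoms: none
Why: Allylic alcohol oxidation with MnO2 takes only the secondary allylic carbinol and neither oxidises nor transposes the tertiary one, so both epimers converge on a single enone.

Step 5
Reactants: 7 (4R)-4-hydroxy-2,4-dimethylcyclohex-2-en-1-one
Product: 8 (4R)-2,4-dimethyl-4-(triethylsilyloxy)cyclohex-2-en-1-one
Conditions: TESOTf, 2,6-lutidine, CH2Cl2, −78 to 0 °C
Reagents that add atoms: triethylsilyl triflate, CC[Si](CC)(CC)OS(=O)(=O)C(F)(F)F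
Why: Silyl ether formation with a silyl triflate is reactive enough for a tertiary alcohol; the ether prevents retro-aldol cleavage in the β-oxy carbonyl compounds ahead and supplies the bulk that steers step 6.

Step 6
Reactants: 8 (4R)-2,4-dimethyl-4-(triethylsilyloxy)cyclohex-2-en-1-one; 9 1,3-dithiane; 10 allyl bromide
Product: 13 (2R,3R,4R)-2-allyl-3-(1,3-dithian-2-yl)-2,4-dimethyl-4-(triethylsilyloxy)cyclohexan-1-one, via 2-lithio-1,3-dithiane 11 (not isolated), via lithium enolate 12 (not isolated)
Conditions: 9, n-BuLi, THF, −30 °C; HMPA, −78 °C; add 8; then 10, −78 to −30 °C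
Reagents that add atoms: n-BuLi, [Li]CCCC (lithium of 11 and 12 only)
Why: Conjugate addition of a sulfur-stabilised carbanion as its HMPA-separated ion pair with in situ enolate alkylation (three-component coupling): the nucleophile should attack C5 anti to the C4 silyloxy group, and allyl bromide should then approach the tetrasubstituted enolate anti to the pseudoaxial dithianyl group, setting C5 and C10 with the two new arms trans.

Step 7
Reactants: 13 (2R,3R,4R)-2-allyl-3-(1,3-dithian-2-yl)-2,4-dimethyl-4-(triethylsilyloxy)cyclohexan-1-one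
Product: 14 (1R,2R,6R)-2-allyl-2,6-dimethyl-3-oxo-6-(triethylsilyloxy)cyclohexane-1-carbaldehyde
Conditions: MeI, CaCO3, MeCN/H2O (9:1), 40 °C
Reagents that add atoms: water, O
Why: Alkylative dithiane hydrolysis, in which S-methylation makes sulfur a leaving group and water captures the thionium ion, runs under CaCO3-buffered near-neutral conditions that spare the alkene, the TES ether and the epimerisable, elimination-prone C5 position.

Step 8
Reactants: 14 (1R,2R,6R)-2-allyl-2,6-dimethyl-3-oxo-6-(triethylsilyloxy)cyclohexane-1-carbaldehyde; 15 1-propynylmagnesium bromide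
Product: 16 (2R,3S,4R)-2-allyl-3-(1-hydroxybut-2-yn-1-yl)-2,4-dimethyl-4-(triethylsilyloxy)cyclohexan-1-one (both C6 epimers)
Conditions: 15 (1.2 equiv), THF, −78 to −20 °C
Reagents that add atoms: none
Why: Chemoselective 1,2-addition of an alkynyl Grignard reagent, since the aldehyde is far more electrophilic than the C1 ketone flanked by quaternary C10 and the weakly basic acetylide should not trigger β-elimination; the C6 epimer mixture is corrected in steps 9 and 10.

Step 9
Reactants: 16 (2R,3S,4R)-2-allyl-3-(1-hydroxybut-2-yn-1-yl)-2,4-dimethyl-4-(triethylsilyloxy)cyclohexan-1-one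
Product: 17 (2R,3R,4R)-2-allyl-3-(but-2-ynoyl)-2,4-dimethyl-4-(triethylsilyloxy)cyclohexan-1-one
Conditions: Dess–Martin periodinane, CH2Cl2, 0 °C to rt
Reagents that add atoms: none
Why: Dess–Martin oxidation is mild and non-basic and should turn both C6 epimers into one ynone without epimerising C5 or expelling the β-silyloxy group.

Step 10
Reactants: 17 (2R,3R,4R)-2-allyl-3-(but-2-ynoyl)-2,4-dimethyl-4-(triethylsilyloxy)cyclohexan-1-one
Product: 18 (2R,3S,4R)-2-allyl-3-[(1S)-1-hydroxybut-2-yn-1-yl]-2,4-dimethyl-4-(triethylsilyloxy)cyclohexan-1-one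
Conditions: Ru[(S,S)-TsDPEN](p-cymene) (5 mol %), i-PrOH, rt
Reagents that add atoms: none
Why: Noyori asymmetric transfer hydrogenation of an ynone, in which the (S,S)-catalyst places the alkyne where an aryl group normally sits and delivers hydride to give the (6S)-propargylic alcohol under catalyst control, while the dialkyl C1 ketone is not a substrate for this catalyst.

Step 11
Reactants: 18 (2R,3S,4R)-2-allyl-3-[(1S)-1-hydroxybut-2-yn-1-yl]-2,4-dimethyl-4-(triethylsilyloxy)cyclohexan-1-one; 19 diethylphosphonoacetic acid
Product: 20 (1S)-1-[(1S,2R,6R)-2-allyl-2,6-dimethyl-3-oxo-6-(triethylsilyloxy)cyclohexyl]but-2-yn-1-yl (diethoxyphosphoryl)acetate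
Conditions: 19, DCC, DMAP (cat.), CH2Cl2, 0 °C to rt
Reagents that add atoms: none
Why: Steglich-type esterification, which for phosphonoacetic acids probably runs through a slim and highly electrophilic phosphonoketene, should cope with the hindered but still open-chain C6 hydroxyl, retains C6 because only the O–H bond reacts, and gives an O6 group smaller than a bulky silyl ether.

Step 12
Reactants: 20 (1S)-1-[(1S,2R,6R)-2-allyl-2,6-dimethyl-3-oxo-6-(triethylsilyloxy)cyclohexyl]but-2-yn-1-yl (diethoxyphosphoryl)acetate
Product: 21 (4R,5S,6S,10R)-6β-[(diethoxyphosphoryl)acetoxy]-4α-(triethylsilyloxy)eudesma-7,11-dien-1-one (5α-H, 10β-methyl)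
Conditions: second-generation Grubbs catalyst RuCl2(=CHPh)(PCy3)(H2IMes) (10 mol %), ethylene (1 atm), toluene (0.005 M), 70 °C
Reagents that add atoms: none
Why: This is a ring-closing enyne metathesis, a reaction type well established for 1,7-enynes with internal alkynes: the ruthenium alkylidene forms at the unhindered allyl terminus (on C8), adds to the tethered alkyne by [2+2] cycloaddition so that C8 bonds to C7, and opening of the ruthenacyclobutene leaves a vinylcarbene on C11. That carbene picks up a methylene (C13) from ethylene or from the allyl terminus of a second molecule of 20, which finishes the isopropenyl group and hands the metal on, so the step is a net isomerisation with no atom lost. Ring B (C5, C6, C7, C8, C9, C10) closes in the exo mode to a six-membered ring, whereas endo closure (C8 to C11) would demand a seven-membered ring and a carbene on the more crowded C7. No stereocentre is created, and the trans-diequatorial arrangement of the two arms on ring A, fixed in step 6, keeps C8 and C7 within reach of each other. The step needs initiation at the alkene and exo regiochemistry, and the substrate secures both because the monosubstituted allyl alkene is the only easily metathesised site, the methyl cap and the branched propargylic carbon shield the alkyne from direct attack, and the ketone, ester, phosphonate and silyl ether are inert to the catalyst. Ethylene speeds release of the hindered C11 carbene and suppresses oligomerisation, and if it should add across the alkyne first, the resulting butadiene closes onto the allyl group to the same diene 21.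

Step 13
Reactants: 21 (4R,5S,6S,10R)-6β-[(diethoxyphosphoryl)acetoxy]-4α-(triethylsilyloxy)eudesma-7,11-dien-1-one
Product: 22 (4R,5S,6R,7S,10R)-6β-[(diethoxyphosphoryl)acetoxy]-4α-(triethylsilyloxy)eudesman-1-one (7β-isopropyl, 7α-H)
Conditions: H2 (10 bar), 5% Rh/Al2O3, EtOAc, rt
Reagents that add atoms: none
Why: Heterogeneous catalytic hydrogenation (syn addition from the adsorbed face) should saturate the isopropenyl bond first and then bind C7=C8 through the α face, because the β face is walled off by the axial C14 methyl and the pseudoaxial 6β-acyloxy group, so hydrogen reaches C7 from below and the isopropyl group ends up β and equatorial; rhodium is chosen for its low tendency to allylic C–O hydrogenolysis and double-bond migration, and no arene is present yet.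

Step 14
Reactants: 22 (4R,5S,6R,7S,10R)-6β-[(diethoxyphosphoryl)acetoxy]-4α-(triethylsilyloxy)eudesman-1-one; 23 benzaldehyde
Product: 24 (4R,5S,6R,7S,10R)-6β-[(E)-cinnamoyloxy]-4α-(triethylsilyloxy)eudesman-1-one
Conditions: 23, LiCl, DBU, MeCN, 0 °C to rt
Reagents that add atoms: none
Why: Horner–Wadsworth–Emmons olefination under Masamune–Roush conditions, in which the lithium-chelated phosphonoacetate is deprotonated by DBU (too weak a base to enolise the C1 ketone) at a site remote from the crowded C6, and reaction with a non-enolisable aromatic aldehyde should give the (E)-cinnamate.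

Step 15
Reactants: 24 (4R,5S,6R,7S,10R)-6β-[(E)-cinnamoyloxy]-4α-(triethylsilyloxy)eudesman-1-one
Product: 26 (1R,4R,5S,6R,7S,10R)-6β-[(E)-cinnamoyloxy]eudesmane-1β,4α-diol (CNP0114792.1), via silyl-protected 1β-alcohol 25 (not isolated)
Conditions: NaBH4, MeOH/THF, 0 °C; then 1 M aq HCl, rt
Reagents that add atoms: none
Why: Diastereoselective borohydride reduction followed by acid-catalysed silyl ether cleavage in the same flask: hydride should attack C1 axially from the α face, away from the axial C14 methyl, to give the equatorial 1β-alcohol, the conjugated and shielded ester is inert to NaBH4, and dilute acid then frees the tertiary 4α-hydroxyl.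

Compound list
1 | (R)-(−)-linalool, (3R)-3,7-dimethylocta-1,6-dien-3-ol | CC(C)=CCC[C@@](C)(O)C=C | starting material
2 | 3,3-dimethyl-5-[(3R)-3-hydroxy-3-methylpent-4-en-1-yl]-1,2,4-trioxolane (secondary ozonide) | CC1(C)OOC(CC[C@@](C)(O)C=C)O1 | intermediate
3 | (4R)-4-hydroxy-4-methylhex-5-enal (open form of its lactol) | O=CCC[C@@](C)(O)C=C | intermediate
4 | isopropenylmagnesium bromide | CC(=C)[Mg]Br | starting material
5 | (6R)-2,6-dimethylocta-1,7-diene-3,6-diol, both C3 epimers | CC(=C)C(O)CC[C@@](C)(O)C=C | intermediate
6 | (4R)-2,4-dimethylcyclohex-2-ene-1,4-diol, both C1 epimers | CC1=C[C@](C)(O)CCC1O | intermediate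
7 | (4R)-4-hydroxy-2,4-dimethylcyclohex-2-en-1-one | CC1=C[C@](C)(O)CCC1=O | intermediate
8 | (4R)-2,4-dimethyl-4-(triethylsilyloxy)cyclohex-2-en-1-one | CC1=C[C@](C)(O[Si](CC)(CC)CC)CCC1=O | intermediate
9 | 1,3-dithiane | C1CSCSC1 | starting material
10 | allyl bromide | C=CCBr | starting material
11 | 2-lithio-1,3-dithiane | [Li]C1SCCCS1 | intermediate
12 | lithium enolate (C1–O–Li, C1=C10) of the 1,4-adduct, dithianyl on C5 trans to the C4 silyloxy group | CC1=C(O[Li])CC[C@@](C)(O[Si](CC)(CC)CC)[C@@H]1C2SCCCS2 | intermediate
13 | (2R,3R,4R)-2-allyl-3-(1,3-dithian-2-yl)-2,4-dimethyl-4-(triethylsilyloxy)cyclohexan-1-one | C=CC[C@@]1(C)C(=O)CC[C@@](C)(O[Si](CC)(CC)CC)[C@@H]1C2SCCCS2 | intermediate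
14 | (1R,2R,6R)-2-allyl-2,6-dimethyl-3-oxo-6-(triethylsilyloxy)cyclohexane-1-carbaldehyde | C=CC[C@@]1(C)C(=O)CC[C@@](C)(O[Si](CC)(CC)CC)[C@@H]1C=O | intermediate
15 | 1-propynylmagnesium bromide | CC#C[Mg]Br | starting material
16 | (2R,3S,4R)-2-allyl-3-(1-hydroxybut-2-yn-1-yl)-2,4-dimethyl-4-(triethylsilyloxy)cyclohexan-1-one, both C6 epimers | C=CC[C@@]1(C)C(=O)CC[C@@](C)(O[Si](CC)(CC)CC)[C@@H]1C(O)C#CC | intermediate
17 | (2R,3R,4R)-2-allyl-3-(but-2-ynoyl)-2,4-dimethyl-4-(triethylsilyloxy)cyclohexan-1-one | C=CC[C@@]1(C)C(=O)CC[C@@](C)(O[Si](CC)(CC)CC)[C@@H]1C(=O)C#CC | intermediate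
18 | (2R,3S,4R)-2-allyl-3-[(1S)-1-hydroxybut-2-yn-1-yl]-2,4-dimethyl-4-(triethylsilyloxy)cyclohexan-1-one | C=CC[C@@]1(C)C(=O)CC[C@@](C)(O[Si](CC)(CC)CC)[C@@H]1[C@H](O)C#CC | intermediate
19 | diethylphosphonoacetic acid | CCOP(=O)(CC(=O)O)OCC | starting material
20 | (1S)-1-[(1S,2R,6R)-2-allyl-2,6-dimethyl-3-oxo-6-(triethylsilyloxy)cyclohexyl]but-2-yn-1-yl (diethoxyphosphoryl)acetate (enyne precursor) | C=CC[C@@]1(C)C(=O)CC[C@@](C)(O[Si](CC)(CC)CC)[C@@H]1[C@H](OC(=O)CP(=O)(OCC)OCC)C#CC | intermediate
21 | (4R,5S,6S,10R)-6β-[(diethoxyphosphoryl)acetoxy]-4α-(triethylsilyloxy)eudesma-7,11-dien-1-one | CC(=C)C1=CC[C@@]2(C)C(=O)CC[C@@](C)(O[Si](CC)(CC)CC)[C@@H]2[C@@H]1OC(=O)CP(=O)(OCC)OCC | intermediate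
22 | (4R,5S,6R,7S,10R)-6β-[(diethoxyphosphoryl)acetoxy]-4α-(triethylsilyloxy)eudesman-1-one | CC(C)[C@@H]1CC[C@@]2(C)C(=O)CC[C@@](C)(O[Si](CC)(CC)CC)[C@@H]2[C@@H]1OC(=O)CP(=O)(OCC)OCC | intermediate
23 | benzaldehyde | O=Cc1ccccc1 | starting material
24 | (4R,5S,6R,7S,10R)-6β-[(E)-cinnamoyloxy]-4α-(triethylsilyloxy)eudesman-1-one | CC(C)[C@@H]1CC[C@@]2(C)C(=O)CC[C@@](C)(O[Si](CC)(CC)CC)[C@@H]2[C@@H]1OC(=O)/C=C/c1ccccc1 | intermediate
25 | (1R,4R,5S,6R,7S,10R)-6β-[(E)-cinnamoyloxy]-4α-(triethylsilyloxy)eudesman-1β-ol | CC(C)[C@@H]1CC[C@@]2(C)[C@H](O)CC[C@@](C)(O[Si](CC)(CC)CC)[C@@H]2[C@@H]1OC(=O)/C=C/c1ccccc1 | intermediate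
26 | (1R,4R,5S,6R,7S,10R)-6β-[(E)-cinnamoyloxy]eudesmane-1β,4α-diol, CNP0114792.1 | CC(C)[C@@H]1CC[C@@]2(C)[C@H](O)CC[C@@](C)(O)[C@@H]2[C@@H]1OC(=O)/C=C/c1ccccc1 | target

Total step count: 15. Longest linear sequence: 15 steps, from 1 to 26.

Steps most likely to fail

Step 12. The carbene on C8 may reach the shielded internal alkyne too slowly. Catalyst decay or oligomerisation through the allyl termini could then overtake ring closure. The fallback separates the two bond formations.
- It sets out from 20.
- Intermolecular enyne cross-metathesis with ethylene uses the small methylidene carrier to convert the alkyne into a 2,3-disubstituted butadiene. Conditions are raised ethylene pressure, second-generation Grubbs catalyst and toluene at 80 °C.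
- This should give (1S)-1-[(1S,2R,6R)-2-allyl-2,6-dimethyl-3-oxo-6-(triethylsilyloxy)cyclohexyl]-3-methyl-2-methylidenebut-3-en-1-yl (diethoxyphosphoryl)acetate F1, which is isolated.
- Ordinary ring-closing diene metathesis then joins the allyl group and the C7 methylene. It uses the second-generation Hoveyda–Grubbs catalyst RuCl2(=CH-C6H4-2-O-i-Pr)(H2IMes) under an argon purge.
- This closes C7=C8 and comes back to the route at 21.

Step 6. Attack at the C1 carbonyl may compete with slow attack at the neopentyl-like C5. Enolate equilibration before allylation, or poor facial selectivity next to C4, is also possible. The fallback replaces the lithium carbanion by a soft organocopper hydroxymethyl equivalent.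
- It sets out from 8.
- Copper-catalysed 1,4-addition of (isopropoxydimethylsilyl)methylmagnesium chloride (CuBr·SMe2, THF, −40 °C) should give the chloromagnesium enolate F2.
- Allylation of this enolate in the same flask with 10 and HMPA gives (2R,3R,4R)-2-allyl-3-{[isopropoxy(dimethyl)silyl]methyl}-2,4-dimethyl-4-(triethylsilyloxy)cyclohexan-1-one F3.
- Tamao oxidation then gives (2R,3S,4R)-2-allyl-3-(hydroxymethyl)-2,4-dimethyl-4-(triethylsilyloxy)cyclohexan-1-one F4. The fluoride-free variant (H2O2, KHCO3, THF/MeOH) is used to spare the TES ether.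
- Dess–Martin oxidation of F4 comes back to the route at 14.

Step 13. Loss of the allylic ester by hydrogenolysis is one risk. Another is 1,4-addition or migration to a tetrasubstituted alkene that stalls. A third is insufficient face discrimination on the metal surface. The fallback splits the reduction and changes the control element at C7 from surface adsorption to a free radical.
- It sets out from 21.
- Homogeneous hydrogenation with RhCl(PPh3)3 (H2, benzene/EtOH) should saturate only the 1,1-disubstituted C11=C13 bond. The product is 6β-[(diethoxyphosphoryl)acetoxy]-4α-(triethylsilyloxy)eudesm-7-en-1-one F5.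
- Hydrogen-atom-transfer hydrogenation (Mn(dpm)3, PhSiH3, t-BuOOH, i-PrOH, rt) then places H on C8 and generates the tertiary C7 radical.
- That radical should be quenched from the open α face to give the more stable equatorial isopropyl group, without any metal-surface C–O cleavage.
- The sequence comes back to the route at 22.

Further compounds
F1 | step 12 | (1S)-1-[(1S,2R,6R)-2-allyl-2,6-dimethyl-3-oxo-6-(triethylsilyloxy)cyclohexyl]-3-methyl-2-methylidenebut-3-en-1-yl (diethoxyphosphoryl)acetate | C=CC[C@@]1(C)C(=O)CC[C@@](C)(O[Si](CC)(CC)CC)[C@@H]1[C@H](OC(=O)CP(=O)(OCC)OCC)C(=C)C(C)=C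
F2 | step 6 | chloromagnesium enolate of the copper-catalysed 1,4-adduct (silylmethyl group on C5 trans to the C4 silyloxy group) | CC1=C(O[Mg]Cl)CC[C@@](C)(O[Si](CC)(CC)CC)[C@@H]1C[Si](C)(C)OC(C)C
F3 | step 6 | (2R,3R,4R)-2-allyl-3-{[isopropoxy(dimethyl)silyl]methyl}-2,4-dimethyl-4-(triethylsilyloxy)cyclohexan-1-one | C=CC[C@@]1(C)C(=O)CC[C@@](C)(O[Si](CC)(CC)CC)[C@@H]1C[Si](C)(C)OC(C)C
F4 | step 6 | (2R,3S,4R)-2-allyl-3-(hydroxymethyl)-2,4-dimethyl-4-(triethylsilyloxy)cyclohexan-1-one | C=CC[C@@]1(C)C(=O)CC[C@@](C)(O[Si](CC)(CC)CC)[C@@H]1CO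
F5 | step 13 | (4R,5S,6S,10R)-6β-[(diethoxyphosphoryl)acetoxy]-4α-(triethylsilyloxy)eudesm-7-en-1-one | CC(C)C1=CC[C@@]2(C)C(=O)CC[C@@](C)(O[Si](CC)(CC)CC)[C@@H]2[C@@H]1OC(=O)CP(=O)(OCC)OCC
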